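The runs were generated by integration from invented constants, and the scatter is random.

A leftover opens this: ochre, the flask with the least free base, holds 3.00 equiv of it against 1.00 equiv of nucleophile, so one base per electrophile still leaves 2.00 equiv.

| setting | Friday's | Monday's | Thursday's | violet | ochre | grey |
|---|---|---|---|---|---|---|
| electrophile | 0.10 M | 0.10 M | 0.10 M | 0.10 M | 0.10 M | 0.10 M |
| nucleophile | 1 equiv | 1 equiv | 1 equiv | 1.00 equiv | 1.00 equiv | 1.00 equiv |
| free base | 3.8 equiv | 5.5 equiv | 11 equiv | 12.0 equiv | 3.00 equiv | 6.00 equiv |
| remark | run made earlier | run made earlier | run made earlier |  |  |  |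
| time |  |  |  | 8.0 min | 8.0 min | 8.0 min |

| run | time / min | electrophile / % | target / % |
|---|---|---|---|
| Friday's | 0.333 | 97.3 | 2.4 |
| Friday's | 0.667 | 94.1 | 7.0 |
| Friday's | 1.00 | 89.2 | 8.2 |
| Friday's | 2.00 | 83.2 | 14.7 |
| Friday's | 4.00 | 68.6 | 21.1 |
| Monday's | 0.333 | 98.0 | 3.1 |
| Monday's | 0.667 | 92.6 | 5.4 |
| Monday's | 1.00 | 91.3 | 7.5 |
| Monday's | 2.00 | 82.3 | 16.4 |
| Monday's | 4.00 | 71.3 | 19.6 |
| Thursday's | 0.333 | 96.6 | 4.0 |
| Thursday's | 1.00 | 90.0 | 9.2 |
| Thursday's | 2.00 | 82.4 | 14.9 |
| Thursday's | 3.00 | 76.9 | 17.9 |
| Thursday's | 4.00 | 69.6 | 19.9 |

(scatter of a reading: 1 percentage point)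

- what was read earlier has a scatter of 1 percentage point, one standard deviation

- part of the electrophile that has reacted at the end, violet
- part of the electrophile that has reacted at the end, ochre
- part of the electrophile that has reacted at the end, grey
- what raising the equivalents of free base from its lowest to its highest value here does to the part of the electrophile that has reacted (changes below 5 percentage points count as none) (it falls / it rises / no change)

Within the scatter of a reading, the runs show no effect of the base charge on the electrophile. At 4.00 min the electrophile reads 68.6%, 71.3% and 69.6% at 3.8 equiv, 5.5 equiv and 11 equiv, with no order in the charge. So I pool the runs. Let x be c(electrophile) over its starting value. It averages 69.8% there and 90.2% at 1.00 min.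

S = (1/x − 1)/t = 0.108 min⁻¹

S is the rise per minute of the reciprocal of x; for equal partners it is the second-order rate constant times the starting c(electrophile). The earlier pooled reading gives 0.109 min⁻¹, so S reads steady within the scatter. The first-order constant, by contrast, drops from 0.104 min⁻¹ to 0.0898 min⁻¹.

Now I bracket the answer at 8.0 min. Loosely, it lies between the 30.2% already reacted and the 60.3% that a constant pace gives.

Above, first order, which ignores the falling nucleophile: 1 − x² = 51.2%

Below, both partners falling together: 1 − 1/(1 + S·t) = 46.4%

Since S reads steady, I commit to the lower bound for violet, ochre and grey alike, with no trend. The forecast says 47% for violet, 47% for ochre and 47% for grey, with ochre's range 41% to 53%, and no change. That lies inside my bracket, above my own number. Its ground: “The rate is therefore effectively zero order in base over this range”.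

The flask gives 46.3% for violet, 46.1% for ochre and 46.2% for grey, a change of 0.17 percentage points: no change.

    electrophile + nucleophile → acid set free + target (k = 0.0180 L mol⁻¹ s⁻¹)
    nucleophile + acid set free ⇌ protonated nucleophile, settled at all times (K = 6100 L mol⁻¹)
    acid set free + free base ⇌ salt of the base, settled at all times (K = 70000 L mol⁻¹)
    target → over-reaction product A (k = 0.00320 s⁻¹)
    acid set free + free base ⇌ idle adduct, settled at all times (K = 310 L mol⁻¹)
    target → over-reaction product B (k = 1.40 × 10⁻⁶ s⁻¹)

S put grey at 46.4%. Take grey's recipe with 2.50 equiv of nucleophile, so the partners stand at M = 2.50: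

reacted = 1 − (M − 1)/(M·exp((M − 1)·S·t) − 1) = 81.6%

That flask has 81.3%. In grey at 2.79 min, the electrophile's half-life by the step making target is 8.4 min, while target's half-life by loss to over-reaction product A alone is shorter, 3.6 min. At 8.00 min grey makes target at 0.799 of the rate at which it uses it up, each step taken net, and holds 20.2% of target beside 26.0% of over-reaction product A.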